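The plan rests on forming the C18–C19 bond last among the ring bonds. C19 is the bridgehead shared by the piperidine and the cycloheptene ring of a 3-azabicyclo[4.3.1]decene. Its outward C–H bond lies beside C13 of cyclopentene ring A, five atoms from C18 along C16–C13–C12. A rhodium carbenoid at C18 inserts into this bond. One operation closes cyclopentane ring B and makes C19 quaternary with retention. The precursor is the azatricyclic alpha-diazo benzyl ester with C6 already quaternary, nitrogen masked as a methyl carbamate and all three alcohols silylated. The surplus ester carbon is then excised by radical decarboxylation.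

Key step: step 21

Remarks on the chemistry
- Atom labels C1–C22 follow the carbons of the target SMILES from left to right. C23 is the extra ester carbon on C18. TBS = tert-butyldimethylsilyl.
- C19–H is not the only C–H within reach of C18. C15–H2 is also five atoms away (C18–C16–C13–C14–C15) and C20–H2 is six atoms away. Selectivity must therefore come from strain and geometry (see step 21).
- An ester on the C13 side chain would be deprotonated during the C6 alkylation, so C23 is introduced only afterwards (step 18).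
- A benzyl ester is used at C18 so that the hindered acid is freed by hydrogenolysis. This avoids hydroxide next to a methyl carbamate and three silyl ethers.
- Assumption: the sense of induction in step 4 has to be assigned on the first adduct. The ligand enantiomer that gives the (S)-configured enol triflate is used.

Step 1
Reactants: 1 2-bromoprop-2-en-1-ol
Product: 2 [(2-bromoprop-2-en-1-yl)oxy](tert-butyl)dimethylsilane
Conditions: TBSCl, imidazole, CH2Cl2, 0 → 25 °C
Reagents that add atoms: tert-butyldimethylsilyl chloride CC(C)(C)[Si](C)(C)Cl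
Why: Imidazole-promoted O-silylation of a primary allylic alcohol, which leaves the vinyl bromide untouched.

Step 2
Reactants: 3 cyclopent-2-en-1-one
Product: 4 2-iodocyclopent-2-en-1-one
Conditions: I2, pyridine/CH2Cl2, 0 → 25 °C
Reagents that add atoms: iodine II
Why: Alpha-iodination of an enone by conjugate addition of pyridine, iodination of the enolate and elimination (Baylis–Hillman-type mechanism).

Step 3
Reactants: 4 2-iodocyclopent-2-en-1-one; 5 bromo(2-ethoxy-2-oxoethyl)zinc (BrZnCH2CO2Et)
Product: 6 ethyl 2-(5-oxocyclopent-1-en-1-yl)acetate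
Conditions: Pd(dba)2 (3 mol %), P(2-furyl)3 (6 mol %), THF, 25 °C
Reagents that add atoms: none
Why: Negishi coupling of an alpha-iodoenone with a Reformatsky-type zinc reagent under zerovalent palladium places C19 and an ester carbon on C12.

Step 4
Reactants: 6 ethyl 2-(5-oxocyclopent-1-en-1-yl)acetate; 2 [(2-bromoprop-2-en-1-yl)oxy](tert-butyl)dimethylsilane
Product: 9 ethyl 2-[(5S)-5-{3-[(tert-butyldimethylsilyl)oxy]prop-1-en-2-yl}-2-(trifluoromethylsulfonyloxy)cyclopent-1-en-1-yl]acetate, via alkenylmagnesium bromide 7 (not isolated), via bromomagnesium enolate 8 (not isolated)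
Conditions: 2, Mg, Et2O, 0 → 25 °C; Cu(OTf)2 (3 mol %), chiral hydroxyalkyl N-mesityl imidazolinium PF6 salt (4 mol %), 6, slow addition of 7, Et2O, −30 °C; then Comins' reagent, THF, −78 → 0 °C
Reagents that add atoms: Comins' reagent, N-(5-chloropyridin-2-yl)bis(trifluoromethanesulfonimide) FC(F)(F)S(=O)(=O)N(c1ccc(Cl)cn1)S(=O)(=O)C(F)(F)F; magnesium [Mg] (atoms only in 7 and 8)
Why: Copper–NHC-catalysed asymmetric conjugate addition of a Grignard reagent to an alpha-substituted cyclopentenone, in which the ligand selects the face of C13, gives the C11–C12 enolate regiospecifically, and O-triflation fixes it as the tetrasubstituted enol triflate before proton exchange with the acidic C19 methylene can occur.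

Step 5
Reactants: 9 enol triflate; 10 bromo(4-ethoxy-4-oxobutyl)zinc (BrZn(CH2)3CO2Et)
Product: 11 ethyl 4-[(3R)-3-{3-[(tert-butyldimethylsilyl)oxy]prop-1-en-2-yl}-2-(2-ethoxy-2-oxoethyl)cyclopent-1-en-1-yl]butanoate
Conditions: PdCl2(dppf) (5 mol %), LiCl, THF, 50 °C
Reagents that add atoms: none
Why: Negishi coupling of the alkenyl triflate with a functionalised alkylzinc bromide (dppf suppresses beta-hydride elimination) fixes the tetrasubstituted C11=C12 alkene and leaves C13 unchanged (the descriptor changes only by priority).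

Step 6
Reactants: 11 diester
Product: 12 ethyl (3R)-3-{3-[(tert-butyldimethylsilyl)oxy]prop-1-en-2-yl}-5-oxo-1,2,3,4,5,6,7,8-octahydroazulene-4-carboxylate (C19 epimers and enol)
Conditions: KOt-Bu (1.2 equiv), THF (0.01 M), 0 °C; aq NH4Cl
Reagents that add atoms: none
Why: Dieckmann condensation in which the more acidic allylic C19 methylene attacks the remote ester and closes the seven-membered ring, helped by the cis alkene that holds both arms together; the other mode of closure would give the same ketone after step 7.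

Step 7
Reactants: 12 beta-keto ester
Product: 13 (3R)-3-{3-[(tert-butyldimethylsilyl)oxy]prop-1-en-2-yl}-2,3,4,6,7,8-hexahydroazulen-5(1H)-one
Conditions: NaCl, DMSO/H2O, 140 °C
Reagents that add atoms: none
Why: Krapcho dealkoxycarbonylation under neutral conditions removes the C19 ester and protonates the enolate at C19, so the beta,gamma-alkene and C13 should stay in place.

Step 8
Reactants: 14 benzylamine; 15 formaldehyde (as paraformaldehyde)
Product: 16 N-benzyl-1-methoxy-N-(methoxymethyl)methanamine
Conditions: MeOH, K2CO3, 25 °C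
Reagents that add atoms: methanol CO
Why: Aminal-ether formation from a primary amine, formaldehyde and methanol gives a storable precursor of two iminium ions.

Step 9
Reactants: 13 hexahydroazulenone; 16 bis(methoxymethyl)benzylamine
Product: 17 N-benzyl azatricyclic ketone (C6=O; C8 S; C13 R; C19 R; CH2–N–CH2 bridge anti to the C13 side chain)
Conditions: Me3SiCl (2.5 equiv), MeCN, 0 → 40 °C; aq NaHCO3
Reagents that add atoms: none
Why: Double Mannich annulation in which the first iminium ion attacks the dienol at C19 on the face opposite the C13 side chain and the second closes onto C8, which can only bridge cis and can epimerise before closure, so both new centres follow from C13.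

Step 10
Reactants: 17 azatricyclic ketone
Product: 18 N-benzyl azatricyclic C6 nitrile (C6 epimers)
Conditions: TosMIC, KOt-Bu, DME/EtOH, 0 → 40 °C
Reagents that add atoms: p-toluenesulfonylmethyl isocyanide Cc1ccc(cc1)S(=O)(=O)C[N+]#[C-]
Why: Van Leusen reductive cyanation turns the hindered bridge ketone into the nitrile (C7) in one step, and the C6 epimer mixture is irrelevant because C6 is planarised in step 14.

Step 11
Reactants: 19 methyl (S)-3-hydroxypentanoate
Product: 20 methyl (S)-3-[(tert-butyldimethylsilyl)oxy]pentanoate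
Conditions: TBSCl, imidazole, DMF, 25 °C
Reagents that add atoms: tert-butyldimethylsilyl chloride CC(C)(C)[Si](C)(C)Cl
Why: O-silylation of the secondary alcohol, which carries the C3 stereocentre from the chiral pool unchanged.

Step 12
Reactants: 20 silyloxy ester
Product: 21 (S)-3-[(tert-butyldimethylsilyl)oxy]pentan-1-ol
Conditions: i-Bu2AlH (2.2 equiv), CH2Cl2, −78 → 0 °C; aq Rochelle salt
Reagents that add atoms: none
Why: Hydride reduction of the ester to the primary alcohol, with C3 not involved.

Step 13
Reactants: 21 silyloxy alcohol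
Product: 22 (S)-tert-butyl[(1-iodopentan-3-yl)oxy]dimethylsilane
Conditions: I2, PPh3, imidazole, CH2Cl2, 0 °C
Reagents that add atoms: iodine II
Why: Appel-type iodination of the primary alcohol by SN2 displacement of the oxyphosphonium ion.

Step 14
Reactants: 18 C6 nitrile; 22 iodide
Product: 23 N-benzyl azatricyclic quaternary nitrile (C3 S; C6 S; C5 chain over the nitrogen bridge; nitrile over the cycloheptene)
Conditions: LiN(i-Pr)2, THF, −78 °C; 22, DMPU, −78 → 0 °C
Reagents that add atoms: none
Why: Alkylation of a planar tertiary nitrile anion with a primary iodide, in which the C6 face over the carbocyclic bridge is screened by the C13 side chain and C9–H, so the electrophile should enter over the nitrogen bridge and set C6.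

Step 15
Reactants: 23 quaternary nitrile
Product: 25 N-benzyl azatricyclic C7 alcohol, via neopentyl aldehyde 24 (not isolated)
Conditions: i-Bu2AlH, toluene, −78 → 0 °C; aq tartaric acid; then NaBH4, MeOH, 0 °C
Reagents that add atoms: water O
Why: Partial reduction of the nitrile to the N-aluminoimine, hydrolysis, and borohydride reduction of the crude aldehyde give the C7 alcohol without touching C6.

Step 16
Reactants: 25 C7 alcohol
Product: 26 N-benzyl azatricyclic tris(silyl ether)
Conditions: TBSCl, imidazole, DMF, 40 °C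
Reagents that add atoms: tert-butyldimethylsilyl chloride CC(C)(C)[Si](C)(C)Cl
Why: O-silylation of the neopentyl primary alcohol under forcing but standard conditions.

Step 17
Reactants: 26 N-benzyl amine
Product: 27 N-methoxycarbonyl azatricyclic tris(silyl ether)
Conditions: ClCO2Me (5 equiv), 1,2-dichloroethane, 80 °C
Reagents that add atoms: methyl chloroformate COC(=O)Cl
Why: Von Braun-type dealkylation in which the acylammonium ion loses benzyl to chloride, which exchanges the basic carbene-trapping amine for a carbamate that is also the latent N-methyl group.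

Step 18
Reactants: 27 carbamate
Product: 29 azatricyclic C23 carboxylic acid (C13 S; C16 S), via B-alkyl-9-BBN 28 (not isolated)
Conditions: 9-BBN-H, THF, 60 °C; then CuOAc (10 mol %), 1,10-phenanthroline (10 mol %), KOt-Bu (1.1 equiv), CO2 (1 atm), toluene, 100 °C; cold 1 M HCl
Reagents that add atoms: carbon dioxide O=C=O; 9-borabicyclo[3.3.1]nonane [H]B1C2CCCC1CCC2 (boron only in 28)
Why: Hydroboration followed by copper-catalysed carboxylation of the alkylborane, in which 9-BBN adds to the only accessible alkene through the conformer with C13–H next to the CH2 terminus and attacks anti to the bulky C12 side, which sets C16, while the tetrasubstituted alkene is inert.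

Step 19
Reactants: 29 acid
Product: 30 azatricyclic benzyl ester
Conditions: BnBr, K2CO3, DMF, 25 °C
Reagents that add atoms: benzyl bromide BrCc1ccccc1
Why: SN2 O-alkylation of the carboxylate gives an ester that can later be cleaved without base.

Step 20
Reactants: 30 benzyl ester
Product: 32 azatricyclic alpha-diazo benzyl ester with bridgehead C19–H, via trifluoroacetyl ester 31 (not isolated)
Conditions: LiN(SiMe3)2, THF, −78 °C; CF3CO2CH2CF3; 5 % HCl wash; then MsN3, Et3N, H2O, MeCN, 25 °C
Reagents that add atoms: methanesulfonyl azide CS(=O)(=O)N=[N+]=[N-]; 2,2,2-trifluoroethyl trifluoroacetate O=C(OCC(F)(F)F)C(F)(F)F (atoms only in 31)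
Why: Deacylative diazo transfer (Regitz type), in which Claisen trifluoroacetylation activates C18 and the sulfonyl azide delivers N2 with loss of the trifluoroacetyl group, while C16 is not epimerisable.

Step 21
Reactants: 32 alpha-diazo benzyl ester
Product: 33 tetracyclic C18 benzyl ester (ring B closed; C19 S quaternary; ester drawn trans to C17)
Conditions: Rh2(O2CCPh3)4 (2 mol %), CH2Cl2, −78 → −20 °C, 32 added over 2 h
Reagents that add atoms: none
Why: The dirhodium tetracarboxylate (divalent rhodium) expels N2 and the electrophilic carbenoid at C18 inserts through a concerted three-centre, hydride-transfer-like transition state into the outward C19–H bond, which is the intramolecular 1,5 C–H insertion of alpha-diazo esters known for cyclopentane synthesis. Ring B (C12–C13–C16–C18–C19) closes in a five-membered-ring-forming transition state in which C18 takes the place of the hydrogen. C19 becomes quaternary with retention, which the bicyclic cage enforces because only its outer face is open, and C18 is a new but irrelevant stereocentre, expected with the ester trans to C17 and away from C6. The chemoselectivity needed is insertion over 1,2-hydride shift from C16–H: the bulky, electron-rich triphenylacetate ligands and the low temperature slow the shift, the C17 oxygen makes C16–H a poorer hydride donor, and the favoured side-chain conformer already holds C18 in contact with C19–H. The site selectivity needed is over C15–H2 (also five atoms away but leading to a strained norbornene), C20–H2 (six atoms away and on the other side of the alkene plane) and C7–H2 (seven-membered ring), while cyclopropanation of C11=C12 would give a bicyclo[2.1.0]pentane and the carbamate nitrogen is too poor a donor to form an ylide. C19–H lies near the nodal plane of the C11=C12 pi bond, so it counts as a hindered tertiary rather than an activated allylic C–H bond, and this is where the route carries its risk.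

Step 22
Reactants: 33 tetracyclic benzyl ester
Product: 34 tetracyclic C18 carboxylic acid
Conditions: H2 (1 atm), Pd/C, EtOAc, 25 °C
Reagents that add atoms: none
Why: Hydrogenolysis of the benzyl ester under neutral conditions; the tetrasubstituted alkene, carbamate and silyl ethers are inert.

Step 23
Reactants: 34 acid
Product: 36 tetracyclic carbamate with C18 as CH2, via thiohydroxamate ester 35 (not isolated)
Conditions: 1-hydroxypyridine-2(1H)-thione, DCC, DMAP (cat.), CH2Cl2, 0 °C, dark; then t-BuSH, hν (tungsten lamp), toluene, 25 °C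
Reagents that add atoms: 1-hydroxypyridine-2(1H)-thione ON1C=CC=CC1=S (atoms only in 35)
Why: Barton decarboxylation, in which the secondary C18 radical takes hydrogen from the thiol faster than it can attack C12 (that would need a bicyclo[2.1.0]pentane), and the C18 stereocentre disappears.

Step 24
Reactants: 36 carbamate
Product: 37 N-methyl tetracyclic tris(silyl ether)
Conditions: LiAlH4, THF, 65 °C
Reagents that add atoms: none
Why: Exhaustive hydride reduction of the methyl carbamate to the N-methyl amine; partial loss of silyl groups would be harmless before step 25.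

Step 25
Reactants: 37 tris(silyl ether)
Product: 38 target CNP0221997.1 (C3 S; C6 S; C8 R; C13 S; C16 S; C19 S)
Conditions: n-Bu4NF, THF, 50 °C
Reagents that add atoms: none
Why: Fluoride-mediated cleavage of the three silyl ethers, with no stereocentre involved.

Compound list
1 | 2-bromoprop-2-en-1-ol | C=C(Br)CO | starting material
2 | [(2-bromoprop-2-en-1-yl)oxy](tert-butyl)dimethylsilane | C=C(Br)CO[Si](C)(C)C(C)(C)C | intermediate
3 | cyclopent-2-en-1-one | O=C1C=CCC1 | starting material
4 | 2-iodocyclopent-2-en-1-one | O=C1CCC=C1I | intermediate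
5 | bromo(2-ethoxy-2-oxoethyl)zinc | CCOC(=O)C[Zn]Br | starting material
6 | ethyl 2-(5-oxocyclopent-1-en-1-yl)acetate | CCOC(=O)CC1=CCCC1=O | intermediate
7 | {3-[(tert-butyldimethylsilyl)oxy]prop-1-en-2-yl}magnesium bromide | C=C([Mg]Br)CO[Si](C)(C)C(C)(C)C | intermediate
8 | bromomagnesium enolate of the conjugate adduct | Br[Mg]OC1=C(CC(=O)OCC)[C@@H](CC1)C(=C)CO[Si](C)(C)C(C)(C)C | intermediate
9 | (5S) enol triflate | O=S(=O)(OC1=C(CC(=O)OCC)[C@@H](CC1)C(=C)CO[Si](C)(C)C(C)(C)C)C(F)(F)F | intermediate
10 | bromo(4-ethoxy-4-oxobutyl)zinc | CCOC(=O)CCC[Zn]Br | starting material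
11 | (3R) cyclopentene diester | CCOC(=O)CCCC1=C(CC(=O)OCC)[C@@H](CC1)C(=C)CO[Si](C)(C)C(C)(C)C | intermediate
12 | bicyclic beta-keto ester (ester on C19) | CCOC(=O)C1C(=O)CCCC2=C1[C@@H](CC2)C(=C)CO[Si](C)(C)C(C)(C)C | intermediate
13 | (3R) hexahydroazulenone | O=C1CCCC2=C(C1)[C@@H](CC2)C(=C)CO[Si](C)(C)C(C)(C)C | intermediate
14 | benzylamine | NCc1ccccc1 | starting material
15 | formaldehyde | C=O | starting material
16 | N-benzyl-1-methoxy-N-(methoxymethyl)methanamine | COCN(Cc1ccccc1)COC | intermediate
17 | N-benzyl azatricyclic ketone | O=C1[C@H]2CCC3=C([C@@H](CC3)C(=C)CO[Si](C)(C)C(C)(C)C)[C@@H]1CN(Cc4ccccc4)C2 | intermediate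
18 | N-benzyl azatricyclic nitrile (C6 epimers) | N#CC1[C@H]2CCC3=C([C@@H](CC3)C(=C)CO[Si](C)(C)C(C)(C)C)[C@@H]1CN(Cc4ccccc4)C2 | intermediate
19 | methyl (S)-3-hydroxypentanoate | CC[C@H](O)CC(=O)OC | starting material
20 | methyl (S)-3-[(tert-butyldimethylsilyl)oxy]pentanoate | CC[C@H](O[Si](C)(C)C(C)(C)C)CC(=O)OC | intermediate
21 | (S)-3-[(tert-butyldimethylsilyl)oxy]pentan-1-ol | CC[C@H](O[Si](C)(C)C(C)(C)C)CCO | intermediate
22 | (S)-tert-butyl[(1-iodopentan-3-yl)oxy]dimethylsilane | CC[C@H](O[Si](C)(C)C(C)(C)C)CCI | intermediate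
23 | N-benzyl quaternary nitrile | CC[C@H](O[Si](C)(C)C(C)(C)C)CC[C@]1(C#N)[C@H]2CCC3=C([C@@H](CC3)C(=C)CO[Si](C)(C)C(C)(C)C)[C@@H]1CN(Cc4ccccc4)C2 | intermediate
24 | N-benzyl C7 aldehyde | CC[C@H](O[Si](C)(C)C(C)(C)C)CC[C@]1(C=O)[C@H]2CCC3=C([C@@H](CC3)C(=C)CO[Si](C)(C)C(C)(C)C)[C@@H]1CN(Cc4ccccc4)C2 | intermediate
25 | N-benzyl C7 alcohol | CC[C@H](O[Si](C)(C)C(C)(C)C)CC[C@]1(CO)[C@H]2CCC3=C([C@@H](CC3)C(=C)CO[Si](C)(C)C(C)(C)C)[C@@H]1CN(Cc4ccccc4)C2 | intermediate
26 | N-benzyl tris(silyl ether) | CC[C@H](O[Si](C)(C)C(C)(C)C)CC[C@]1(CO[Si](C)(C)C(C)(C)C)[C@H]2CCC3=C([C@@H](CC3)C(=C)CO[Si](C)(C)C(C)(C)C)[C@@H]1CN(Cc4ccccc4)C2 | intermediate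
27 | N-methoxycarbonyl tris(silyl ether) | CC[C@H](O[Si](C)(C)C(C)(C)C)CC[C@]1(CO[Si](C)(C)C(C)(C)C)[C@H]2CCC3=C([C@@H](CC3)C(=C)CO[Si](C)(C)C(C)(C)C)[C@@H]1CN(C(=O)OC)C2 | intermediate
28 | B-alkyl-9-BBN (boron on C18) | CC[C@H](O[Si](C)(C)C(C)(C)C)CC[C@]1(CO[Si](C)(C)C(C)(C)C)[C@H]2CCC3=C([C@@H](CC3)[C@@H](CO[Si](C)(C)C(C)(C)C)CB4C5CCCC4CCC5)[C@@H]1CN(C(=O)OC)C2 | intermediate
29 | azatricyclic carboxylic acid | CC[C@H](O[Si](C)(C)C(C)(C)C)CC[C@]1(CO[Si](C)(C)C(C)(C)C)[C@H]2CCC3=C([C@@H](CC3)[C@@H](CO[Si](C)(C)C(C)(C)C)CC(=O)O)[C@@H]1CN(C(=O)OC)C2 | intermediate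
30 | azatricyclic benzyl ester | CC[C@H](O[Si](C)(C)C(C)(C)C)CC[C@]1(CO[Si](C)(C)C(C)(C)C)[C@H]2CCC3=C([C@@H](CC3)[C@@H](CO[Si](C)(C)C(C)(C)C)CC(=O)OCc4ccccc4)[C@@H]1CN(C(=O)OC)C2 | intermediate
31 | alpha-trifluoroacetyl benzyl ester | CC[C@H](O[Si](C)(C)C(C)(C)C)CC[C@]1(CO[Si](C)(C)C(C)(C)C)[C@H]2CCC3=C([C@@H](CC3)[C@@H](CO[Si](C)(C)C(C)(C)C)C(C(=O)C(F)(F)F)C(=O)OCc4ccccc4)[C@@H]1CN(C(=O)OC)C2 | intermediate
32 | azatricyclic alpha-diazo benzyl ester (key-step precursor) | CC[C@H](O[Si](C)(C)C(C)(C)C)CC[C@]1(CO[Si](C)(C)C(C)(C)C)[C@H]2CCC3=C([C@@H](CC3)[C@@H](CO[Si](C)(C)C(C)(C)C)C(=[N+]=[N-])C(=O)OCc4ccccc4)[C@@H]1CN(C(=O)OC)C2 | intermediate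
33 | tetracyclic C18 benzyl ester (key-step product) | CC[C@H](O[Si](C)(C)C(C)(C)C)CC[C@]1(CO[Si](C)(C)C(C)(C)C)[C@H]2CCC3=C4[C@@H](CC3)[C@@H](CO[Si](C)(C)C(C)(C)C)[C@H](C(=O)OCc5ccccc5)[C@]41CN(C(=O)OC)C2 | intermediate
34 | tetracyclic C18 acid | CC[C@H](O[Si](C)(C)C(C)(C)C)CC[C@]1(CO[Si](C)(C)C(C)(C)C)[C@H]2CCC3=C4[C@@H](CC3)[C@@H](CO[Si](C)(C)C(C)(C)C)[C@H](C(=O)O)[C@]41CN(C(=O)OC)C2 | intermediate
35 | thiohydroxamate (Barton) ester | CC[C@H](O[Si](C)(C)C(C)(C)C)CC[C@]1(CO[Si](C)(C)C(C)(C)C)[C@H]2CCC3=C4[C@@H](CC3)[C@@H](CO[Si](C)(C)C(C)(C)C)[C@H](C(=O)ON5C=CC=CC5=S)[C@]41CN(C(=O)OC)C2 | intermediate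
36 | decarboxylated tetracyclic carbamate | CC[C@H](O[Si](C)(C)C(C)(C)C)CC[C@]1(CO[Si](C)(C)C(C)(C)C)[C@H]2CCC3=C4[C@@H](CC3)[C@@H](CO[Si](C)(C)C(C)(C)C)C[C@]41CN(C(=O)OC)C2 | intermediate
37 | N-methyl tris(silyl ether) | CC[C@H](O[Si](C)(C)C(C)(C)C)CC[C@]1(CO[Si](C)(C)C(C)(C)C)[C@H]2CCC3=C4[C@@H](CC3)[C@@H](CO[Si](C)(C)C(C)(C)C)C[C@]41CN(C)C2 | intermediate
38 | CNP0221997.1 | CC[C@H](O)CC[C@]1(CO)[C@H]2CCC3=C4[C@@H](CC3)[C@@H](CO)C[C@]41CN(C)C2 | target

Total step count: 25. Longest linear sequence: 20 steps (steps 2–7, 9, 10 and 14–25, from cyclopent-2-en-1-one).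

Steps most likely to fail

1. Step 21. Migration of the tertiary C16 hydrogen to the carbenoid carbon may outrun insertion into the hindered bridgehead C–H bond. Insertion may also drift to other C–H bonds.
   - The fallback ties C17–O and C23 into a five-membered ring, because cyclic alpha-diazo carbonyl compounds are known to resist migration of tertiary beta-hydrogens. It also removes C23 in a different way.
   - It sets out from 29. HF·pyridine in THF removes the two primary silyl groups, and the C17 alcohol closes onto the acid to give hydroxy lactone F1. TBSCl/imidazole re-protects C7–OH to give silyl lactone F2.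
   - LiN(SiMe3)2 and CF3CO2CH2CF3 give trifluoroacetyl lactone F3, and MsN3/Et3N gives diazo lactone F4.
   - Rh2(OAc)4 or Rh2(O2CCPh3)4 closes ring B to the cis-fused pentacyclic lactone F5.
   - i-Bu2AlH at −78 °C gives lactol F6. Stoichiometric RhCl(PPh3)3 in toluene at 110 °C decarbonylates its open hydroxy aldehyde form to C17 alcohol F7. TBSCl/imidazole then comes back to the route at 36.

2. Step 4. The Grignard reagent may deprotonate the acidic C19 methylene of 6 instead of adding, or the facial selectivity at C13 may be poor.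
   - The fallback gives up induction and separates diastereomers. It sets out from 6 and 2.
   - The achiral cuprate R2CuLi (from 2, t-BuLi and CuI), followed by Comins' reagent, gives racemic 9. Steps 5–7 carry this to racemic 13.
   - (S)-1-Phenylethylamine, paraformaldehyde and methanol give bis(methoxymethyl)-(S)-1-phenylethylamine F8. With Me3SiCl, as in step 9, this converts racemic 13 into two diastereomeric ketones that are separated by chromatography.
   - The isomer with the wanted core is N-(1-phenylethyl) ketone F9. 1-Chloroethyl chloroformate gives chloroethyl carbamate F10, and warm methanol gives secondary amine F11. BnBr/K2CO3 comes back to the route at 17.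

3. Step 9. The Lewis-acidic medium may move the C11=C12 alkene into conjugation with the ketone, which also endangers C13. The reaction may stop after one aminomethylation, or the bridge may form on the wrong face.
   - The fallback builds the piperidine under basic, reversible conditions. It sets out from 13.
   - Two rounds of LiN(i-Pr)2 and dimethyl(methylidene)ammonium iodide give bis(dimethylaminomethyl) ketone F12. MeI gives bis(trimethylammonium) diiodide F13.
   - Heating with benzylamine 14 and K2CO3 in aqueous ethanol eliminates trimethylamine to the transient bis(methylene) ketone F14. Benzylamine adds to this twice (double aza-Michael addition) under thermodynamic control, which comes back to the route at 17.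

Further compounds
F1 | step 21 | hydroxy lactone (C7–OH free) | CC[C@H](O[Si](C)(C)C(C)(C)C)CC[C@]1(CO)[C@H]2CCC3=C([C@@H](CC3)[C@@H]4CC(=O)OC4)[C@@H]1CN(C(=O)OC)C2
F2 | step 21 | silyl lactone | CC[C@H](O[Si](C)(C)C(C)(C)C)CC[C@]1(CO[Si](C)(C)C(C)(C)C)[C@H]2CCC3=C([C@@H](CC3)[C@@H]4CC(=O)OC4)[C@@H]1CN(C(=O)OC)C2
F3 | step 21 | trifluoroacetyl lactone | CC[C@H](O[Si](C)(C)C(C)(C)C)CC[C@]1(CO[Si](C)(C)C(C)(C)C)[C@H]2CCC3=C([C@@H](CC3)[C@@H]4C(C(=O)C(F)(F)F)C(=O)OC4)[C@@H]1CN(C(=O)OC)C2
F4 | step 21 | diazo lactone | CC[C@H](O[Si](C)(C)C(C)(C)C)CC[C@]1(CO[Si](C)(C)C(C)(C)C)[C@H]2CCC3=C([C@@H](CC3)[C@@H]4C(=[N+]=[N-])C(=O)OC4)[C@@H]1CN(C(=O)OC)C2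
F5 | step 21 | pentacyclic lactone | CC[C@H](O[Si](C)(C)C(C)(C)C)CC[C@]1(CO[Si](C)(C)C(C)(C)C)[C@H]2CCC3=C4[C@@H](CC3)[C@H]5COC(=O)[C@H]5[C@]41CN(C(=O)OC)C2
F6 | step 21 | lactol | CC[C@H](O[Si](C)(C)C(C)(C)C)CC[C@]1(CO[Si](C)(C)C(C)(C)C)[C@H]2CCC3=C4[C@@H](CC3)[C@H]5COC(O)[C@H]5[C@]41CN(C(=O)OC)C2
F7 | step 21 | C17 alcohol | CC[C@H](O[Si](C)(C)C(C)(C)C)CC[C@]1(CO[Si](C)(C)C(C)(C)C)[C@H]2CCC3=C4[C@@H](CC3)[C@@H](CO)C[C@]41CN(C(=O)OC)C2
F8 | step 4 | bis(methoxymethyl)-(S)-1-phenylethylamine | C[C@H](N(COC)COC)c1ccccc1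
F9 | step 4 | N-(1-phenylethyl) ketone | O=C1[C@H]2CCC3=C([C@@H](CC3)C(=C)CO[Si](C)(C)C(C)(C)C)[C@@H]1CN([C@@H](C)c4ccccc4)C2
F10 | step 4 | chloroethyl carbamate | O=C1[C@H]2CCC3=C([C@@H](CC3)C(=C)CO[Si](C)(C)C(C)(C)C)[C@@H]1CN(C(=O)OC(C)Cl)C2
F11 | step 4 | secondary amine | O=C1[C@H]2CCC3=C([C@@H](CC3)C(=C)CO[Si](C)(C)C(C)(C)C)[C@@H]1CNC2
F12 | step 9 | bis(dimethylaminomethyl) ketone | O=C1C(CN(C)C)CCC2=C(C1CN(C)C)[C@@H](CC2)C(=C)CO[Si](C)(C)C(C)(C)C
F13 | step 9 | bis(trimethylammonium) diiodide | O=C1C(C[N+](C)(C)C)CCC2=C(C1C[N+](C)(C)C)[C@@H](CC2)C(=C)CO[Si](C)(C)C(C)(C)C.[I-].[I-]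
F14 | step 9 | bis(methylene) ketone | O=C1C(=C)CCC2=C(C1=C)[C@@H](CC2)C(=C)CO[Si](C)(C)C(C)(C)C
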